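**Plan**

1. Retrosynthesis: the acetal–lactone bicycle is opened to a hydroxy aldehyde acid, which comes from C–C cleavage of a 3,4-trans-disubstituted cyclopentanone. The bond from the quaternary carbon C2 of the octahydronaphthalene to the bicycle is cut to a tertiary radical plus a 2-chlorocyclopentenone. The decalin is cut at C4a–C8a and C6–C7, then at C1–C2.
2. Forward: a γ,δ-unsaturated β-keto ester aldehyde undergoes catalytic Michael addition to pentenone. One base-mediated cascade then closes ring B (C4a–C8a, Michael addition) and ring A (C6–C7, aldol condensation). Both ring carbonyls are erased through a bis(enol triflate); the ester becomes the acid and its redox-active ester; radical coupling, cyclopentanone cleavage and acetal lactonisation finish the route.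
3. Enabling feature: ring A (C4a, C5–C8, C8a) is a methyl ketone in disguise. C8 is the carbonyl carbon and C8a and C7 are its two α-carbons. They face a 1,3-dielectrophile across the gem-dimethyl carbon C5: C4a as the β-carbon of an enone (temporary C3 ketone in ring B) and C6 as a non-enolisable aldehyde. The C8 ketone is later turned into the C8=C8a alkene, whose position is fixed by the only possible enolisation.
4. Stereochemistry: C1 comes from the catalyst-controlled Michael addition. C4a comes from the all-equatorial chair closure of ring B, relayed from C1. C2 and the bridge carbon come from radical addition anti to the C1 methyl group and anti to the cyclopentenone side chain. The carbinol and ring carbons of the bicycle come from a catalytic glyoxylate-ene reaction; the acetal carbon is fixed by the bicycle.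

Key step: step 5

Assumptions: the ligand enantiomer in step 4 is chosen so that 9 is formed as drawn; the one in step 11 is assigned by analogy with the usual sense of induction of that catalyst. C2 of 9–18 is drawn as one epimer; its configuration is erased at the radical stage (step 15). In names, R* is the 1,2,5,5-tetramethyl-1,2,3,4,4a,5,6,7-octahydronaphthalen-2-yl group with the target's configuration; its CIP labels change with the neighbour, so the SMILES define it.

**Step 1**
Reactants: 1 2,2-dimethylpropane-1,3-diol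
Product: 2 2,2-dimethylpropanedial
Conditions: (COCl)2, DMSO, CH2Cl2, −78 °C; Et3N, −78 → 0 °C; used as dried solution
Reagents that add atoms: none
Why: Swern oxidation of both primary alcohols should stop cleanly at the non-enolisable dialdehyde.

**Step 2**
Reactants: 3 methyl 2-methyl-3-oxobutanoate; 2 2,2-dimethylpropanedial (3 equiv)
Product: 5 methyl 5-hydroxy-2,6,6-trimethyl-3,7-dioxoheptanoate (stereoisomer mixture), via dianion 4 (not isolated)
Conditions: NaH, THF, 0 °C; n-BuLi, 0 °C; add to 2, −78 °C; aq. NH4Cl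
Reagents that add atoms: none
Why: acetoacetate dianion aldol addition, in which the terminal carbon of the 1,3-dianion attacks one aldehyde group; the excess of symmetric dialdehyde should hold the reaction at mono-addition.

**Step 3**
Reactants: 5 methyl 5-hydroxy-2,6,6-trimethyl-3,7-dioxoheptanoate
Product: 7 methyl (4E)-2,6,6-trimethyl-3,7-dioxohept-4-enoate, via mesylate 6 (not isolated)
Conditions: MsCl, Et3N, CH2Cl2, 0 °C → rt
Reagents that add atoms: none
Why: mesylation and E1cB elimination of the β-mesyloxy ketone should give the (E)-enone; the aldehyde has no α-hydrogen and stays untouched.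

**Step 4**
Reactants: 7 methyl (4E)-2,6,6-trimethyl-3,7-dioxohept-4-enoate; 8 (3E)-pent-3-en-2-one
Product: 9 methyl (2S,4E)-2,6,6-trimethyl-3,7-dioxo-2-[(2R)-4-oxopentan-2-yl]hept-4-enoate
Conditions: [Pd(BINAP)(H2O)2](OTf)2 (5 mol%, ligand of the appropriate hand for 9), THF, −20 °C
Reagents that add atoms: none
Why: enantioselective Michael addition of the chiral palladium enolate of the α-methyl β-keto ester to the acid-activated enone; the ligand fixes the face of the enone β-carbon (the methyl-bearing stereocentre) and of the enolate (quaternary carbon).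

**Step 5**
Reactants: 9 methyl (2S,4E)-2,6,6-trimethyl-3,7-dioxo-2-[(2R)-4-oxopentan-2-yl]hept-4-enoate
Product: 12 methyl (1R,2S,4aR,8aR)-1,2,5,5-tetramethyl-3,8-dioxo-1,2,3,4,4a,5,8,8a-octahydronaphthalene-2-carboxylate, via Michael adduct 10 (not isolated), via aldol 11 (not isolated)
Conditions: DBU (2 equiv), MeCN (0.02 M), 0 °C → rt, then 60 °C
Reagents that add atoms: none
Why: DBU enolises the methyl ketone of 9 reversibly; the internal enolate (the carbon that becomes C8a) adds to the β-carbon of the enone (future C4a) to give cyclohexanone 10, then the terminal enolate of the acetyl group attacks the aldehyde (C7 to C6) to give aldol 11, whose E1cB dehydration makes the sequence irreversible. The closest known reaction types are the second conjugate addition of a base-mediated double Michael annulation of γ,δ-unsaturated β-keto esters and the aldol condensation of a Robinson annulation. Ring B closes by a 6-endo-trig Michael addition and ring A by a 6-(enolendo)-exo-trig aldol addition. C4a is set in a chair transition state in which the existing C1 methyl group, the acetyl group and the tertiary alkyl group are all equatorial, which places the C4a substituent cis to the C1 methyl group; C8a is epimerisable and should settle trans to both neighbours (it becomes sp2 in step 6). The step needs the Michael addition to win over aldol attack of the terminal enolate on the ring-B ketone: that ketone is flanked by the quaternary carbon and its aldol adduct can revert, the terminal enolate can reach the enone only through an eight-membered ring, and the aldehyde has no α-hydrogen and comes within reach only once ring B exists.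

**Step 6**
Reactants: 12 methyl (1R,2S,4aR,8aR)-1,2,5,5-tetramethyl-3,8-dioxo-1,2,3,4,4a,5,8,8a-octahydronaphthalene-2-carboxylate
Product: 14 methyl (1R,2S,4aS)-1,2,5,5-tetramethyl-3,8-bis(trifluoromethanesulfonyloxy)-1,2,4a,5-tetrahydronaphthalene-2-carboxylate, via bis-enolate 13 (not isolated)
Conditions: KN(SiMe3)2 (2.5 equiv), THF, −78 → −20 °C; PhNTf2 (2.5 equiv), −78 °C → rt
Reagents that add atoms: N-phenylbis(trifluoromethanesulfonimide), O=S(=O)(N(c1ccccc1)S(=O)(=O)C(F)(F)F)C(F)(F)F
Why: enol triflate formation with no regiochemical choice: the ring-A enone can be deprotonated only at C8a (C5 is quaternary), the ring-B ketone only at C4 (C2 is quaternary), so the triflates mark exactly the C8=C8a and C3=C4 positions.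

**Step 7**
Reactants: 14 methyl (1R,2S,4aS)-1,2,5,5-tetramethyl-3,8-bis(trifluoromethanesulfonyloxy)-1,2,4a,5-tetrahydronaphthalene-2-carboxylate
Product: 15 methyl (1R,2R,4aS)-1,2,5,5-tetramethyl-1,2,4a,5-tetrahydronaphthalene-2-carboxylate
Conditions: Pd(OAc)2 (10 mol%), PPh3 (20 mol%), n-Bu3N, HCO2H, DMF, 60 °C
Reagents that add atoms: none
Why: palladium-catalysed formate reduction of vinyl triflates (oxidative addition of zerovalent palladium, formate-to-hydride exchange, reductive elimination) replaces each OTf by H without moving the double bonds.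

**Step 8**
Reactants: 15 methyl (1R,2R,4aS)-1,2,5,5-tetramethyl-1,2,4a,5-tetrahydronaphthalene-2-carboxylate
Product: 16 methyl (1R,2R,4aS)-1,2,5,5-tetramethyl-1,2,3,4,4a,5,6,7-octahydronaphthalene-2-carboxylate
Conditions: KO2CN=NCO2K (excess, portionwise), AcOH, MeOH–pyridine, 0 °C → rt
Reagents that add atoms: none
Why: diimide reduction is expected to saturate the two cis-disubstituted alkenes (C3=C4 and C6=C7) and leave the more hindered trisubstituted C8=C8a alkene, without metal-induced alkene migration.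

**Step 9**
Reactants: 16 methyl (1R,2R,4aS)-1,2,5,5-tetramethyl-1,2,3,4,4a,5,6,7-octahydronaphthalene-2-carboxylate
Product: 17 (1R,2R,4aS)-1,2,5,5-tetramethyl-1,2,3,4,4a,5,6,7-octahydronaphthalene-2-carboxylic acid
Conditions: NaSEt, DMF, 100 °C; aq. HCl
Reagents that add atoms: none
Why: thiolate SN2 demethylation attacks the unhindered methyl carbon, so the congested tertiary ester carbonyl need not be approached.

**Step 10**
Reactants: 17 (1R,2R,4aS)-1,2,5,5-tetramethyl-1,2,3,4,4a,5,6,7-octahydronaphthalene-2-carboxylic acid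
Product: 18 1,3-dioxoisoindolin-2-yl (1R,2R,4aS)-1,2,5,5-tetramethyl-1,2,3,4,4a,5,6,7-octahydronaphthalene-2-carboxylate
Conditions: N-hydroxyphthalimide, DIC, DMAP (cat.), CH2Cl2, rt
Reagents that add atoms: N-hydroxyphthalimide, O=C1c2ccccc2C(=O)N1O
Why: carbodiimide esterification gives the redox-active ester needed for reductive decarboxylation.

**Step 11**
Reactants: 19 cyclopentene (excess); 20 methyl 2-oxoacetate
Product: 21 methyl (2R)-2-[(1R)-cyclopent-2-en-1-yl]-2-hydroxyacetate
Conditions: [Cu((R,R)-t-Bu-box)](SbF6)2 (10 mol%), CH2Cl2, 0 °C → rt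
Reagents that add atoms: none
Why: catalytic asymmetric carbonyl-ene reaction; the chelated glyoxylate is attacked on one face (carbinol centre) and the endo ene transition state should set the ring carbon.

**Step 12**
Reactants: 21 methyl (2R)-2-[(1R)-cyclopent-2-en-1-yl]-2-hydroxyacetate
Product: 22 methyl (2R)-2-[(tert-butyldimethylsilyl)oxy]-2-[(1R)-cyclopent-2-en-1-yl]acetate
Conditions: TBSCl, imidazole, DMF, rt
Reagents that add atoms: tert-butyldimethylsilyl chloride, CC(C)(C)[Si](C)(C)Cl
Why: standard silylation protects the carbinol against the oxidations that follow.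

**Step 13**
Reactants: 22 methyl (2R)-2-[(tert-butyldimethylsilyl)oxy]-2-[(1R)-cyclopent-2-en-1-yl]acetate
Product: 23 methyl (2R)-2-[(tert-butyldimethylsilyl)oxy]-2-[(1R)-4-oxocyclopent-2-en-1-yl]acetate
Conditions: Rh2(cap)4 (1 mol%, cap = caprolactamate), t-BuOOH, K2CO3, CH2Cl2, rt
Reagents that add atoms: tert-butyl hydroperoxide, CC(C)(C)OO
Why: peroxyl-radical allylic oxidation should convert the unhindered allylic CH2 remote from the side chain into the enone carbonyl, giving the 4-substituted cyclopent-2-enone.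

**Step 14**
Reactants: 23 methyl (2R)-2-[(tert-butyldimethylsilyl)oxy]-2-[(1R)-4-oxocyclopent-2-en-1-yl]acetate
Product: 24 methyl (2R)-2-[(tert-butyldimethylsilyl)oxy]-2-[(1R)-3-chloro-4-oxocyclopent-2-en-1-yl]acetate
Conditions: PhICl2, pyridine, CH2Cl2, 0 °C → rt
Reagents that add atoms: (dichloroiodo)benzene, ClI(Cl)c1ccccc1
Why: pyridine-mediated α-halogenation of an enone (conjugate addition of pyridine, chlorination of the enolate, elimination) puts chlorine on the α-carbon, the later handle for a regiodefined enolate.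

**Step 15**
Reactants: 18 1,3-dioxoisoindolin-2-yl (1R,2R,4aS)-1,2,5,5-tetramethyl-1,2,3,4,4a,5,6,7-octahydronaphthalene-2-carboxylate; 24 methyl (2R)-2-[(tert-butyldimethylsilyl)oxy]-2-[(1R)-3-chloro-4-oxocyclopent-2-en-1-yl]acetate (1.5 equiv)
Product: 25 methyl (2R)-2-[(tert-butyldimethylsilyl)oxy]-2-[(1R,2R)-3-chloro-4-oxo-2-R*-cyclopentyl]acetate (epimers at the chlorine-bearing carbon)
Conditions: Ru(bpy)3(PF6)2 (1 mol%), Hantzsch ester, i-Pr2NEt, CH2Cl2, blue LEDs, rt
Reagents that add atoms: none
Why: photoredox decarboxylative Giese addition of the tertiary radical to the enone β-carbon; the radical should be attacked on its equatorial face anti to the neighbouring C1 methyl group (quaternary carbon) and the enone anti to its C4 side chain (bridge carbon).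

**Step 16**
Reactants: 25 methyl (2R)-2-[(tert-butyldimethylsilyl)oxy]-2-[(1R,2R)-3-chloro-4-oxo-2-R*-cyclopentyl]acetate
Product: 27 methyl (2R)-2-[(tert-butyldimethylsilyl)oxy]-2-[(1R,2S)-4-[(tert-butyldimethylsilyl)oxy]-2-R*-cyclopent-3-en-1-yl]acetate, via lithium enolate 26 (not isolated)
Conditions: LiCuMe2, THF, −78 → −30 °C; TBSCl, HMPA, −78 → 0 °C; aq. NH4Cl
Reagents that add atoms: tert-butyldimethylsilyl chloride, CC(C)(C)[Si](C)(C)Cl
Why: reductive dechlorination of the α-chloro ketone by the cuprate gives the enolate only on the hindered side, and O-silylation preserves that regiochemistry.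

**Step 17**
Reactants: 27 methyl (2R)-2-[(tert-butyldimethylsilyl)oxy]-2-[(1R,2S)-4-[(tert-butyldimethylsilyl)oxy]-2-R*-cyclopent-3-en-1-yl]acetate
Product: 29 (3R,4R)-4-[(tert-butyldimethylsilyl)oxy]-5-methoxy-5-oxo-3-[(1R)-2-oxo-1-R*-ethyl]pentanoic acid, via hydroxy ketone 28 (not isolated)
Conditions: OsO4 (2 mol%), NaIO4, 2,6-lutidine, dioxane–H2O, 0 °C → rt
Reagents that add atoms: sodium periodate, [Na+].[O-]I(=O)(=O)=O; water, O
Why: Lemieux–Johnson oxidation: the electron-rich silyl enol ether should be osmylated much faster than the hindered trisubstituted alkene, and periodate cleaves the resulting α-hydroxy ketone to aldehyde and acid.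

**Step 18**
Reactants: 29 (3R,4R)-4-[(tert-butyldimethylsilyl)oxy]-5-methoxy-5-oxo-3-[(1R)-2-oxo-1-R*-ethyl]pentanoic acid
Product: 32 methyl (1S,5R,6R,8R)-3-oxo-8-[(1S,2R,4aS)-1,2,5,5-tetramethyl-1,2,3,4,4a,5,6,7-octahydronaphthalen-2-yl]-2,7-dioxabicyclo[3.2.1]octane-6-carboxylate, via hydroxy aldehyde 30 (not isolated), via lactol 31 (not isolated)
Conditions: HF·pyridine, MeCN, 0 °C → rt; then TsOH (cat.), 4 Å molecular sieves, CH2Cl2, rt
Reagents that add atoms: none
Why: desilylation frees the carbinol, which closes onto the aldehyde as a five-membered lactol; acid-catalysed acylal formation with the carboxylic acid then closes the bridging lactone, and the acetal carbon can only take the configuration the bicycle allows.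

**Compound list**

1 | 2,2-dimethylpropane-1,3-diol | OCC(C)(C)CO | starting material
2 | 2,2-dimethylpropanedial | O=CC(C)(C)C=O | intermediate
3 | methyl 2-methyl-3-oxobutanoate (racemic) | COC(=O)C(C)C(C)=O | starting material
4 | sodium lithium 1,3-dienolate (dianion) of 3 | [Na+].[Li+].COC([O-])=C(C)C([O-])=C | intermediate
5 | methyl 5-hydroxy-2,6,6-trimethyl-3,7-dioxoheptanoate (stereoisomer mixture) | COC(=O)C(C)C(=O)CC(O)C(C)(C)C=O | intermediate
6 | methyl 5-(methanesulfonyloxy)-2,6,6-trimethyl-3,7-dioxoheptanoate | COC(=O)C(C)C(=O)CC(OS(C)(=O)=O)C(C)(C)C=O | intermediate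
7 | methyl (4E)-2,6,6-trimethyl-3,7-dioxohept-4-enoate (racemic at C2) | COC(=O)C(C)C(=O)/C=C/C(C)(C)C=O | intermediate
8 | (3E)-pent-3-en-2-one | C/C=C/C(C)=O | starting material
9 | methyl (2S,4E)-2,6,6-trimethyl-3,7-dioxo-2-[(2R)-4-oxopentan-2-yl]hept-4-enoate | COC(=O)[C@](C)(C(=O)/C=C/C(C)(C)C=O)[C@H](C)CC(C)=O | intermediate
10 | methyl (1S,2R,3R,4R)-3-acetyl-1,2-dimethyl-4-(2-methyl-1-oxopropan-2-yl)-6-oxocyclohexane-1-carboxylate | COC(=O)[C@]1(C)C(=O)C[C@@H](C(C)(C)C=O)[C@H](C(C)=O)[C@H]1C | intermediate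
11 | methyl (1R,2S,4aR,8aR)-6-hydroxy-1,2,5,5-tetramethyl-3,8-dioxodecahydronaphthalene-2-carboxylate (C6 epimers) | COC(=O)[C@]1(C)C(=O)C[C@@H]2[C@H](C(=O)CC(O)C2(C)C)[C@H]1C | intermediate
12 | methyl (1R,2S,4aR,8aR)-1,2,5,5-tetramethyl-3,8-dioxo-1,2,3,4,4a,5,8,8a-octahydronaphthalene-2-carboxylate | COC(=O)[C@]1(C)C(=O)C[C@@H]2[C@H](C(=O)C=CC2(C)C)[C@H]1C | intermediate
13 | dipotassium bis-enolate of 12 (C3-enolate and C8 cross-conjugated dienolate) | [K+].[K+].COC(=O)[C@]1(C)C([O-])=C[C@@H]2C(=C([O-])C=CC2(C)C)[C@H]1C | intermediate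
14 | methyl (1R,2S,4aS)-1,2,5,5-tetramethyl-3,8-bis(trifluoromethanesulfonyloxy)-1,2,4a,5-tetrahydronaphthalene-2-carboxylate | COC(=O)[C@]1(C)C(OS(=O)(=O)C(F)(F)F)=C[C@@H]2C(=C(OS(=O)(=O)C(F)(F)F)C=CC2(C)C)[C@H]1C | intermediate
15 | methyl (1R,2R,4aS)-1,2,5,5-tetramethyl-1,2,4a,5-tetrahydronaphthalene-2-carboxylate | COC(=O)[C@]1(C)C=C[C@@H]2C(=CC=CC2(C)C)[C@H]1C | intermediate
16 | methyl (1R,2R,4aS)-1,2,5,5-tetramethyl-1,2,3,4,4a,5,6,7-octahydronaphthalene-2-carboxylate | COC(=O)[C@]1(C)CC[C@@H]2C(=CCCC2(C)C)[C@H]1C | intermediate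
17 | (1R,2R,4aS)-1,2,5,5-tetramethyl-1,2,3,4,4a,5,6,7-octahydronaphthalene-2-carboxylic acid | OC(=O)[C@]1(C)CC[C@@H]2C(=CCCC2(C)C)[C@H]1C | intermediate
18 | 1,3-dioxoisoindolin-2-yl (1R,2R,4aS)-1,2,5,5-tetramethyl-1,2,3,4,4a,5,6,7-octahydronaphthalene-2-carboxylate | O=C(ON1C(=O)c2ccccc2C1=O)[C@]1(C)CC[C@@H]2C(=CCCC2(C)C)[C@H]1C | intermediate
19 | cyclopentene | C1=CCCC1 | starting material
20 | methyl 2-oxoacetate (methyl glyoxylate) | COC(=O)C=O | starting material
21 | methyl (2R)-2-[(1R)-cyclopent-2-en-1-yl]-2-hydroxyacetate | COC(=O)[C@H](O)[C@@H]1CCC=C1 | intermediate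
22 | methyl (2R)-2-[(tert-butyldimethylsilyl)oxy]-2-[(1R)-cyclopent-2-en-1-yl]acetate | COC(=O)[C@H](O[Si](C)(C)C(C)(C)C)[C@@H]1CCC=C1 | intermediate
23 | methyl (2R)-2-[(tert-butyldimethylsilyl)oxy]-2-[(1R)-4-oxocyclopent-2-en-1-yl]acetate | COC(=O)[C@H](O[Si](C)(C)C(C)(C)C)[C@@H]1CC(=O)C=C1 | intermediate
24 | methyl (2R)-2-[(tert-butyldimethylsilyl)oxy]-2-[(1R)-3-chloro-4-oxocyclopent-2-en-1-yl]acetate | COC(=O)[C@H](O[Si](C)(C)C(C)(C)C)[C@@H]1CC(=O)C(Cl)=C1 | intermediate
25 | methyl (2R)-2-[(tert-butyldimethylsilyl)oxy]-2-[(1R,2R)-3-chloro-4-oxo-2-R*-cyclopentyl]acetate (C3 epimers; side chain and R* trans) | COC(=O)[C@H](O[Si](C)(C)C(C)(C)C)[C@@H]1CC(=O)C(Cl)[C@H]1[C@]2(C)CC[C@@H]3C(=CCCC3(C)C)[C@H]2C | intermediate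
26 | lithium enolate of dechlorinated 25 (enolised towards the R*-bearing side) | [Li+].COC(=O)[C@H](O[Si](C)(C)C(C)(C)C)[C@@H]1CC([O-])=C[C@H]1[C@]2(C)CC[C@@H]3C(=CCCC3(C)C)[C@H]2C | intermediate
27 | methyl (2R)-2-[(tert-butyldimethylsilyl)oxy]-2-[(1R,2S)-4-[(tert-butyldimethylsilyl)oxy]-2-R*-cyclopent-3-en-1-yl]acetate | COC(=O)[C@H](O[Si](C)(C)C(C)(C)C)[C@@H]1CC(O[Si](C)(C)C(C)(C)C)=C[C@H]1[C@]2(C)CC[C@@H]3C(=CCCC3(C)C)[C@H]2C | intermediate
28 | methyl (2R)-2-[(tert-butyldimethylsilyl)oxy]-2-[(1R,2R)-3-hydroxy-4-oxo-2-R*-cyclopentyl]acetate (C3 epimers) | COC(=O)[C@H](O[Si](C)(C)C(C)(C)C)[C@@H]1CC(=O)C(O)[C@H]1[C@]2(C)CC[C@@H]3C(=CCCC3(C)C)[C@H]2C | intermediate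
29 | (3R,4R)-4-[(tert-butyldimethylsilyl)oxy]-5-methoxy-5-oxo-3-[(1R)-2-oxo-1-R*-ethyl]pentanoic acid | COC(=O)[C@H](O[Si](C)(C)C(C)(C)C)[C@H](CC(=O)O)[C@@H](C=O)[C@]1(C)CC[C@@H]2C(=CCCC2(C)C)[C@H]1C | intermediate
30 | (3R,4R)-4-hydroxy-5-methoxy-5-oxo-3-[(1R)-2-oxo-1-R*-ethyl]pentanoic acid | COC(=O)[C@H](O)[C@H](CC(=O)O)[C@@H](C=O)[C@]1(C)CC[C@@H]2C(=CCCC2(C)C)[C@H]1C | intermediate
31 | 2-[5-hydroxy-2-(methoxycarbonyl)-4-R*-tetrahydrofuran-3-yl]acetic acid (lactol epimers; ester and acetic acid chain trans, acetic acid chain and R* cis) | COC(=O)[C@@H]1OC(O)[C@@H]([C@]2(C)CC[C@@H]3C(=CCCC3(C)C)[C@H]2C)[C@H]1CC(=O)O | intermediate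
32 | methyl (1S,5R,6R,8R)-3-oxo-8-[(1S,2R,4aS)-1,2,5,5-tetramethyl-1,2,3,4,4a,5,6,7-octahydronaphthalen-2-yl]-2,7-dioxabicyclo[3.2.1]octane-6-carboxylate | COC(=O)[C@@H]1O[C@H]2OC(=O)C[C@@H]1[C@@H]2[C@]1(C)CC[C@@H]2C(=CCCC2(C)C)[C@H]1C | target

**Totals**

Total step count: 18. Longest linear sequence: 14 steps (steps 1–10, then 15–18); the cyclopentenone branch is steps 11–14.

**Steps most likely to fail**

Step 5. Three processes threaten it. The terminal enolate may attack the ring-B ketone precursor in a Robinson-type aldol condensation. The bond made in step 4 may reopen by retro-Michael reaction and erode the methyl-bearing stereocentre. Conjugate addition to the β-carbon next to the gem-dimethyl carbon may be slow. The fallback sets out from 7 and 8 and rejoins at 12. The two Michael additions are run as one amine-catalysed iminium–enamine sequence (9-amino-9-deoxy-epi-quinine, acid co-catalyst, toluene), then TsOH finishes the aldol condensation. The enamine formed by the first conjugate addition sits on the carbon that must attack next, so no enolate regiochemistry has to be controlled and no free enolate is present to reopen the first bond. It passes through the same compounds 9, 10 and 11 in amine-bound form and makes no new compound (F0).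

Step 15. Bond formation between the congested tertiary radical and the enone may be slow, and attack on the wrong face of the radical would give the epimer at the quaternary carbon. The fallback sets out from 12 and 23 and rejoins at 27; it makes the same bond by enolate chemistry while the ring-B ketone is still present.
- Krapcho dealkoxycarbonylation of 12 (LiCl, wet DMSO, 150 °C) gives 1,2,5,5-tetramethyl-1,2,4,4a,5,8a-hexahydronaphthalene-3,8-dione F1.
- Thermodynamic enol silylation of the ring-B ketone (TBSOTf, Et3N, CH2Cl2) gives the tetrasubstituted silyl enol ether F2.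
- Mukaiyama–Michael addition of F2 to 23 (catalytic TBSOTf, CH2Cl2, −78 °C) gives the adduct F3, which already carries the cyclopentanone as its silyl enol ether. Attack is expected anti to the neighbouring methyl group of the enol ether and anti to the side chain of 23.
- The sequence of steps 6–8 then follows: bis-triflation to the bis(enol triflate) F4, formate reduction to the triene F5, and diimide reduction to 27.

Step 13. Hydrogen abstraction at the tertiary allylic position or oxygenation at the other end of the allyl radical would give regioisomeric enones or destroy the ring stereocentre. The fallback sets out from 20 and rejoins at 23; the ring oxygen is in place before the ene reaction.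
- Commercial cyclopent-3-en-1-ol is acetylated to cyclopent-3-en-1-yl acetate F6.
- The same copper-catalysed glyoxylate-ene reaction gives methyl (2R)-2-[(1R)-4-acetoxycyclopent-2-en-1-yl]-2-hydroxyacetate F7, in which the new alkene is already allylic to the acetoxy carbon.
- Silylation (TBSCl, imidazole) gives the silyl ether F8.
- Methanolysis of the acetate (K2CO3, MeOH) gives the allylic alcohol F9.
- Dess–Martin oxidation gives 23.

**Further compounds**

F0 | step 5 | none | none
F1 | step 15 | 1,2,5,5-tetramethyl-1,2,4,4a,5,8a-hexahydronaphthalene-3,8-dione (C2 epimers) | CC1C(=O)C[C@@H]2[C@H](C(=O)C=CC2(C)C)[C@H]1C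
F2 | step 15 | 3-[(tert-butyldimethylsilyl)oxy]-1,2,5,5-tetramethyl-1,4,4a,5-tetrahydronaphthalen-8(8aH)-one | CC1=C(O[Si](C)(C)C(C)(C)C)C[C@@H]2[C@H](C(=O)C=CC2(C)C)[C@H]1C
F3 | step 15 | methyl (2R)-2-[(tert-butyldimethylsilyl)oxy]-2-[4-[(tert-butyldimethylsilyl)oxy]-2-(1,2,5,5-tetramethyl-3,8-dioxo-1,2,3,4,4a,5,8,8a-octahydronaphthalen-2-yl)cyclopent-3-en-1-yl]acetate | COC(=O)[C@H](O[Si](C)(C)C(C)(C)C)[C@@H]1CC(O[Si](C)(C)C(C)(C)C)=C[C@H]1[C@]2(C)C(=O)C[C@@H]3[C@H](C(=O)C=CC3(C)C)[C@H]2C
F4 | step 15 | bis(enol triflate) of F3 (triflates at C3 and C8 of the naphthalene unit) | COC(=O)[C@H](O[Si](C)(C)C(C)(C)C)[C@@H]1CC(O[Si](C)(C)C(C)(C)C)=C[C@H]1[C@]2(C)C(OS(=O)(=O)C(F)(F)F)=C[C@@H]3C(=C(OS(=O)(=O)C(F)(F)F)C=CC3(C)C)[C@H]2C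
F5 | step 15 | methyl (2R)-2-[(tert-butyldimethylsilyl)oxy]-2-[4-[(tert-butyldimethylsilyl)oxy]-2-(1,2,5,5-tetramethyl-1,2,4a,5-tetrahydronaphthalen-2-yl)cyclopent-3-en-1-yl]acetate | COC(=O)[C@H](O[Si](C)(C)C(C)(C)C)[C@@H]1CC(O[Si](C)(C)C(C)(C)C)=C[C@H]1[C@]2(C)C=C[C@@H]3C(=CC=CC3(C)C)[C@H]2C
F6 | step 13 | cyclopent-3-en-1-yl acetate | CC(=O)OC1CC=CC1
F7 | step 13 | methyl (2R)-2-[(1R)-4-acetoxycyclopent-2-en-1-yl]-2-hydroxyacetate (C4 epimers) | COC(=O)[C@H](O)[C@@H]1CC(OC(C)=O)C=C1
F8 | step 13 | methyl (2R)-2-[(1R)-4-acetoxycyclopent-2-en-1-yl]-2-[(tert-butyldimethylsilyl)oxy]acetate | COC(=O)[C@H](O[Si](C)(C)C(C)(C)C)[C@@H]1CC(OC(C)=O)C=C1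
F9 | step 13 | methyl (2R)-2-[(tert-butyldimethylsilyl)oxy]-2-[(1R)-4-hydroxycyclopent-2-en-1-yl]acetate | COC(=O)[C@H](O[Si](C)(C)C(C)(C)C)[C@@H]1CC(O)C=C1
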